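The readings were generated by integration on assumed constants, noise included.

Of the Xo charged, 66% reads as Zu at 120 s in zeta and 87% at 120 s in beta, and I reckon from these two fractions because the new flasks stop at that same time, 2.0 min.

the same everywhere: Dw 5 mol%

| flask | Xo | Jy | remark | time |
|---|---|---|---|---|
| zeta | 0.048 M | 2.5 equiv | run made earlier |  |
| beta | 0.14 M | 2.5 equiv | run made earlier |  |
| Thursday's | 0.050 M | 2.50 equiv |  | 2.0 min |
| Tuesday's | 0.10 M | 2.50 equiv |  | 2.0 min |
| Monday's | 0.20 M | 2.50 equiv |  | 2.0 min |

| run | time / s | Zu / % |
|---|---|---|
| zeta | 10.0 | 6 |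
| zeta | 20.0 | 15 |
| zeta | 30.0 | 24 |
| zeta | 60.0 | 42 |
| zeta | 120 | 66 |
| beta | 10.0 | 16 |
| beta | 30.0 | 43 |
| beta | 60.0 | 69 |
| beta | 80.0 | 77 |
| beta | 120 | 87 |

(scatter of a reading: 1.5 percentage points)

- what was read earlier has a scatter of 1.5 percentage points, one standard deviation
- a reading or a percentage of Zu counts all its forms, free or not
- the concentration of Zu that is asked is that of its free form alone
- "hardly changes" means that all values lie within two and a half points (for a concentration: within two and a half percent of the largest)

* [Zu] (only what is free in solution) at the end for Thursday's, Tuesday's, Monday's, in this order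
* the shape of the row from first to last (falls, then rises / rises all the way / hardly changes / falls all the way / rises, then falls)

Jy is charged at 2.50 equiv, so if one Jy goes per Xo, the fraction of its own charge left does not fall below 60.0%; I freeze it and treat the loss of Xo as pseudo-first-order, so that the fraction not counted as Zu at the stopping time is exp(−L), which makes L, as read from these scattered readings, 1.08 for zeta and 2.04 for beta.

Two extreme versions can be solved in the head. If L ignores the charge, beta repeats zeta's 66%; if L grows in step with the charge, as Jy and Dw both scale with Xo, beta reaches 95.7%. Beta's reading is higher than the first and lower than the second, so beta lies between them, and I carry the power of the charge to which L answers, read from these two runs, the charge exponent 0.595.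

Scaling zeta's L by this power, I reckon the fraction counted as Zu at 2.0 min as 66.9% for Thursday's, 81.2% for Tuesday's and 92.0% for Monday's. These fractions count all forms of Zu, free or not, as the readings do, so they do not give the free concentration asked, and I commit to them for the counted Zu.

The forecast scales its rate constant roughly as the charge to the power 0.7 and gives 0.031 M, 0.079 M and 0.179 M, a row that rises all the way, while saying of the split: “The data do not show how much Zu is bound”.

The flask gives 0.00303 M, 0.00340 M and 0.00216 M, and the shape is rises, then falls.

    Jy + Dz → Ji (k = 3.80 M⁻¹ s⁻¹)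
    Xo + Dw → Dz (k = 8.10 M⁻¹ s⁻¹)
    Xi ⇌ Zu, rate k3*(cs3 - [Zu]) while solid is left; crystals form when [Zu] > cs3 (solubility = 1.60 mM, k = 0.130 s⁻¹)
    Xo + Zu → Ux (k = 0.130 M⁻¹ s⁻¹)
    Ji ⇌ Dw + Zu (K = 0.0560 M, k = 1.10 s⁻¹)

On Monday's, Zu counts 86.1% of the charge at 2.00 min, and nearly all of that is the 85.0% standing as Xi. The charge exponent 0.595 put 66.9% on Thursday's, where the flask counts 68.1% as Zu, and 92.0% on Monday's, where it counts 86.1% as Zu beside 13.6% as Ux.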